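(The runs are calculated with made-up constants; scatter was added.)

Percent of the starting material charged is the unit of these readings, so turn each product reading into the share of reagent left.

the same everywhere: added ligand 1.1 mM

| run | starting material | reagent | free catalyst | remark |
|---|---|---|---|---|
| Sunday's | 0.010 M | 1.1 equiv | 5 mol% | run made earlier |
| Wednesday's | 0.040 M | 1.1 equiv | 5 mol% | run made earlier |
| Tuesday's | 0.020 M | 1.1 equiv | 10 mol% | run made earlier |
| flask | 0.020 M | 1.10 equiv | 5 mol% |  |

| run | time / min | product / % | starting material / % |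
|---|---|---|---|
| Sunday's | 2.00 | 8 | 22 |
| Sunday's | 4.00 | 13 | 14 |
| Sunday's | 6.00 | 24 | 10 |
| Sunday's | 12.0 | 39 | 7 |
| Sunday's | 25.0 | 66 | 3 |
| Wednesday's | 2.00 | 32 | 11 |
| Wednesday's | 4.00 | 52 | 4 |
| Wednesday's | 6.00 | 70 | 3 |
| Wednesday's | 12.0 | 91 | 0 |
| Wednesday's | 25.0 | 101 | 3 |
| Tuesday's | 5.00 | 59 | 1 |
| Tuesday's | 10.0 | 86 | 2 |
| Tuesday's | 15.0 | 96 | 0 |
| Tuesday's | 20.0 | 98 | 0 |
| Tuesday's | 25.0 | 100 | 2 |

(each reading ± 1.5 percentage points)

- factor on the rate of making product when 50% of the starting material are converted if reagent is charged twice over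
- factor on the rate when 50% of the starting material are converted if free catalyst is charged at 1 mol% instead

Read the table run by run, taking b as the share of its charge that the reagent still has, which is one minus product over equivalents charged. Let C0 be the catalyst charged and t the time. Define the reagent clock, κ = ln(1/b)/(t·C0), read below.

Sunday's row at 25.0 min gives 1.22 L mol⁻¹ s⁻¹. Wednesday's row at 4.00 min gives 1.33 L mol⁻¹ s⁻¹. Tuesday's row at 5.00 min gives 1.28 L mol⁻¹ s⁻¹, and its row at 10.0 min gives 1.27 L mol⁻¹ s⁻¹.

These readings lie close together, though the reagent charged runs from 11.0 mM to 44.0 mM. So treat the reagent as pseudo-first-order at a given catalyst charge, and take the mean of one row from each run, κ = 1.28 L mol⁻¹ s⁻¹.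

In the flask, C0 is 1.00 mM, so the reagent should fall at 0.0767 min⁻¹. My reckoning follows: a rate proportional to reagent and to catalyst gives a factor 2 for double reagent and 0.200 for 1 mol% catalyst. Sunday's starting material already stands at 22% at 2.00 min, below 50%, so in Sunday's run that conversion lies before the first reading.

The forecast differs, giving 0.185 for 1 mol% catalyst and 1 for double reagent, the latter on the ground that the “reagent is therefore zero order”.

The flask gives 1.67 for double reagent and 0.274 for 1 mol% catalyst, above my second factor and below my first.

    free catalyst + open intermediate ⇌ catalyst intermediate (K = 2500 L mol⁻¹, k = 14.1 L mol⁻¹ s⁻¹)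
    free catalyst + added ligand ⇌ idle complex, settled at all times (K = 490 L mol⁻¹)
    starting material + free catalyst ⇌ free catalyst + open intermediate (K = 9.84, k = 90.7 L mol⁻¹ s⁻¹)
    reagent + catalyst intermediate → free catalyst + product (k = 1.84 L mol⁻¹ s⁻¹)

The flask reaches 50% conversion of starting material at 0.242 min, and at 0.700 min, at a conversion of 70 percent, its rate stands at 1.5 times the rate at 0.242 min. Run the clock on the flask to 15.0 min: it leaves 31.6% of the reagent, and the flask holds 30.5%.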